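Ring C is cut at C4–C3 and at O–C2, which separates a ring A nitrile oxide (its carbon becomes C4) from a ring B arylacetylene (C3 and C2). One intermolecular [3+2] cycloaddition makes both bonds and stores the 1,3-dicarbonyl relationship of C4 and C2 as a 3,5-diarylisoxazole. The step exploits the position of C4 on C4a of ring A, between the oxygen-bearing carbons C5 and C8a (O1): as MOM ethers these two ortho oxygens make the dipole isolable, and the local symmetry of ring A lets either become O1. The precursor is 2,4,6-tris(methoxymethoxy)-3,5-diprenylbenzonitrile oxide, paired with 4-(methoxymethoxy)phenylacetylene; O3 is added afterwards at the isoxazole C4–H.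

Key step: step 9

Remark: prenyl = 3-methylbut-2-en-1-yl and MOM = methoxymethyl; the target has no stereocenter, so only the geometry of oxime 11 and of enaminone 23 is specified, each as the isomer expected to predominate.

**Route**

Step 1
Reactants: 1 phloroglucinol
Product: 2 1,3,5-tris(methoxymethoxy)benzene
Conditions: MOMCl (3.6 equiv), iPr2NEt (4.5 equiv), CH2Cl2, 0 °C → rt
Reagents that add atoms: chloromethyl methyl ether (MOMCl), COCCl
Why: Amine-mediated O-alkylation of the three phenols with the α-chloro ether (MOM protection) is fast enough to outrun C-alkylation and installs groups that later direct ortho-lithiation and are all removed in the final acid step.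

Step 2
Reactants: 2 1,3,5-tris(methoxymethoxy)benzene; 3 prenyl bromide (1-bromo-3-methylbut-2-ene)
Product: 5 1,3,5-tris(methoxymethoxy)-2-(3-methylbut-2-en-1-yl)benzene, via aryllithium 4 (not isolated)
Conditions: n-BuLi (1.1 equiv), TMEDA, THF, 0 °C; then 3, −78 °C → rt
Reagents that add atoms: none
Why: Directed ortho-metalation at the position flanked by two chelating MOM ethers, then SN2 alkylation of aryllithium 4 by the primary allylic bromide, is the standard way to C-prenylate phloroglucinol ethers and cannot over-alkylate because only one equivalent of base is used.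

Step 3
Reactants: 5 1,3,5-tris(methoxymethoxy)-2-(3-methylbut-2-en-1-yl)benzene; 3 prenyl bromide
Product: 7 1,3,5-tris(methoxymethoxy)-2,4-bis(3-methylbut-2-en-1-yl)benzene, via aryllithium 6 (not isolated)
Conditions: n-BuLi (1.1 equiv), TMEDA, THF, 0 °C; then 3, −78 °C → rt
Reagents that add atoms: none
Why: The same directed ortho-metalation and allylic alkylation sequence is repeated at one of the two equivalent remaining ring positions, each still flanked by two MOM ethers, so a single diprenyl isomer should form.

Step 4
Reactants: 7 1,3,5-tris(methoxymethoxy)-2,4-bis(3-methylbut-2-en-1-yl)benzene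
Product: 10 2,4,6-tris(methoxymethoxy)-3,5-bis(3-methylbut-2-en-1-yl)benzaldehyde, via aryllithium 8 (not isolated), via lithium hemiaminal alkoxide 9 (not isolated)
Conditions: n-BuLi, TMEDA, THF, 0 °C; DMF, 0 °C → rt; then H2O
Reagents that add atoms: N,N-dimethylformamide, CN(C)C=O
Why: The last ring hydrogen lies between two MOM ethers and should be removed by directed ortho-metalation faster than the benzylic CH2 groups of the electron-rich arene, and formylation of aryllithium 8 with DMF gives the aldehyde once the hemiaminal alkoxide 9 collapses on aqueous quench.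

Step 5
Reactants: 10 2,4,6-tris(methoxymethoxy)-3,5-bis(3-methylbut-2-en-1-yl)benzaldehyde
Product: 11 (E)-2,4,6-tris(methoxymethoxy)-3,5-bis(3-methylbut-2-en-1-yl)benzaldehyde oxime
Conditions: NH2OH·HCl, pyridine, EtOH, 60 °C
Reagents that add atoms: hydroxylamine hydrochloride, NO.Cl
Why: Condensation of the aldehyde with hydroxylamine under pyridine buffering (oxime formation) tolerates acetals and alkenes, and the E isomer with hydroxyl anti to the bulky arene is expected, although either isomer would serve in the next step.

Step 6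
Reactants: 11 (E)-2,4,6-tris(methoxymethoxy)-3,5-bis(3-methylbut-2-en-1-yl)benzaldehyde oxime
Product: 12 2,4,6-tris(methoxymethoxy)-3,5-bis(3-methylbut-2-en-1-yl)benzonitrile oxide
Conditions: PhI(OAc)2 (1.1 equiv), TFA (cat.), MeOH, 0 °C → rt
Reagents that add atoms: none
Why: Oxidative dehydrogenation of the aldoxime by the trivalent iodine reagent (ligand exchange at iodine, then loss of iodobenzene and acetic acid) gives the nitrile oxide, which the two flanking MOM-oxy groups shield from dimerisation so that it can be isolated, while the non-halogenating oxidant leaves the prenyl alkenes alone.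

Step 7
Reactants: 13 4-iodophenol
Product: 14 1-iodo-4-(methoxymethoxy)benzene
Conditions: MOMCl, iPr2NEt, CH2Cl2, 0 °C → rt
Reagents that add atoms: chloromethyl methyl ether (MOMCl), COCCl
Why: Standard MOM protection of the phenol (O-alkylation with an α-chloro ether) gives an ether that survives cross-coupling and organolithium chemistry and leaves in the final acid step.

Step 8
Reactants: 14 1-iodo-4-(methoxymethoxy)benzene; 15 trimethylsilylacetylene
Product: 17 1-ethynyl-4-(methoxymethoxy)benzene, via silyl alkyne 16 (not isolated)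
Conditions: PdCl2(PPh3)2 (2 mol%), CuI (4 mol%), Et3N, THF, rt; then MeOH, K2CO3, rt
Reagents that add atoms: none
Why: Sonogashira coupling of the aryl iodide (oxidative addition to zerovalent palladium formed in situ, transmetalation from the copper acetylide, reductive elimination) and then base-catalysed methanolysis of the C–Si bond in the same flask should deliver the terminal arylacetylene.

Step 9
Reactants: 12 2,4,6-tris(methoxymethoxy)-3,5-bis(3-methylbut-2-en-1-yl)benzonitrile oxide; 17 1-ethynyl-4-(methoxymethoxy)benzene
Product: 18 3-[2,4,6-tris(methoxymethoxy)-3,5-bis(3-methylbut-2-en-1-yl)phenyl]-5-[4-(methoxymethoxy)phenyl]isoxazole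
Conditions: 17 (2 equiv), toluene, 80 °C
Reagents that add atoms: none
Why: The linear C≡N–O dipole and the alkyne π bond combine in a concerted, asynchronous suprafacial [3+2] (Huisgen) cycloaddition in which the nitrile oxide carbon bonds to the terminal alkyne carbon (future C4–C3) and the oxygen to the aryl-bearing carbon (future O–C2). The closest known reactions are the additions of mesitonitrile oxide and 2,4,6-trimethoxybenzonitrile oxide to arylacetylenes. The isoxazole is closed by intermolecular cycloaddition, three ring atoms coming from the dipole and two from the alkyne with both ring bonds formed in one transition state, and the aromatic product holds no stereocenter. Regioselectivity is required and follows from the terminal alkyne: its unsubstituted carbon carries the larger HOMO coefficient and is the only end that the shielded dipole carbon can approach, which gives the 3,5-pattern. Chemoselectivity over the prenyl groups comes from the low dipolarophilicity of trisubstituted alkenes and from their meta position, which keeps them out of reach of the dipole within the same molecule, while the two ortho MOM-oxy groups block dimerisation to the furoxan. The neutral conditions leave all four acetals intact and leave C4–H of the isoxazole free for the later oxygenation.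

Step 10
Reactants: 18 3-[2,4,6-tris(methoxymethoxy)-3,5-bis(3-methylbut-2-en-1-yl)phenyl]-5-[4-(methoxymethoxy)phenyl]isoxazole
Product: 21 3-[2,4,6-tris(methoxymethoxy)-3,5-bis(3-methylbut-2-en-1-yl)phenyl]-5-[4-(methoxymethoxy)phenyl]isoxazol-4-ol, via 4-lithioisoxazole 19 (not isolated), via pinacol boronate 20 (not isolated)
Conditions: n-BuLi, THF, −78 °C; iPrOBpin, −78 → 0 °C; then H2O2, aq. NaOH, 0 °C; aq. NH4Cl
Reagents that add atoms: hydrogen peroxide, OO
Why: Direct C4 lithiation of the 3,5-diarylisoxazole, whose only ring hydrogen is acidified by the heterocycle and placed next to the chelating ortho MOM-oxy groups, followed by borylation and peroxide oxidation of the C–B bond (aryl migration from boron to oxygen) should install O3, since ortho-lithiation of ring B and benzylic deprotonation are much slower at −78 °C.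

Step 11
Reactants: 21 3-[2,4,6-tris(methoxymethoxy)-3,5-bis(3-methylbut-2-en-1-yl)phenyl]-5-[4-(methoxymethoxy)phenyl]isoxazol-4-ol
Product: 22 4-(methoxymethoxy)-3-[2,4,6-tris(methoxymethoxy)-3,5-bis(3-methylbut-2-en-1-yl)phenyl]-5-[4-(methoxymethoxy)phenyl]isoxazole
Conditions: MOMCl, iPr2NEt, CH2Cl2, 0 °C → rt
Reagents that add atoms: chloromethyl methyl ether (MOMCl), COCCl
Why: O-Alkylation of the acidic isoxazol-4-ol with MOMCl caps O3 so that the later ring opening does not expose an easily oxidised and isomerised α-hydroxy enaminone, and the cap is shed with the other acetals at the end.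

Step 12
Reactants: 22 4-(methoxymethoxy)-3-[2,4,6-tris(methoxymethoxy)-3,5-bis(3-methylbut-2-en-1-yl)phenyl]-5-[4-(methoxymethoxy)phenyl]isoxazole
Product: 23 (E)-3-amino-2-(methoxymethoxy)-1-[4-(methoxymethoxy)phenyl]-3-[2,4,6-tris(methoxymethoxy)-3,5-bis(3-methylbut-2-en-1-yl)phenyl]prop-2-en-1-one (NH2 cis to the ketone)
Conditions: Mo(CO)6, MeCN/H2O, 80 °C
Reagents that add atoms: none
Why: Reductive N–O cleavage of the isoxazole by zerovalent molybdenum in wet acetonitrile gives the β-amino enone and, unlike catalytic hydrogenation, does not touch the trisubstituted alkenes or the acetals; the hydrogen-bonded geometry with NH2 cis to the ketone is expected.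

Step 13
Reactants: 23 (E)-3-amino-2-(methoxymethoxy)-1-[4-(methoxymethoxy)phenyl]-3-[2,4,6-tris(methoxymethoxy)-3,5-bis(3-methylbut-2-en-1-yl)phenyl]prop-2-en-1-one
Product: 24 6,8-diprenylkaempferol (3,5,7-trihydroxy-2-(4-hydroxyphenyl)-6,8-bis(3-methylbut-2-en-1-yl)-4H-chromen-4-one)
Conditions: aq. HCl (3 M), MeOH, 50 °C, argon
Reagents that add atoms: water, O
Why: Acid methanolysis removes the five MOM groups, a freed ortho hydroxyl of ring A adds to the C2 ketone and water is lost while the C4 iminium is hydrolysed with loss of ammonia (cyclodehydration of a 1-(2-hydroxyaryl)-1,3-dicarbonyl equivalent to a 4H-chromen-4-one), and because the two ortho oxygens are equivalent only one flavonol can form.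

**Compound list**

1 | phloroglucinol | Oc1cc(O)cc(O)c1 | starting material
2 | 1,3,5-tris(methoxymethoxy)benzene | COCOc1cc(OCOC)cc(OCOC)c1 | intermediate
3 | prenyl bromide (1-bromo-3-methylbut-2-ene) | CC(C)=CCBr | starting material
4 | [2,4,6-tris(methoxymethoxy)phenyl]lithium | [Li]c1c(OCOC)cc(OCOC)cc1OCOC | intermediate (not isolated)
5 | 1,3,5-tris(methoxymethoxy)-2-(3-methylbut-2-en-1-yl)benzene | CC(C)=CCc1c(OCOC)cc(OCOC)cc1OCOC | intermediate
6 | [2,4,6-tris(methoxymethoxy)-3-(3-methylbut-2-en-1-yl)phenyl]lithium | CC(C)=CCc1c(OCOC)c([Li])c(OCOC)cc1OCOC | intermediate (not isolated)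
7 | 1,3,5-tris(methoxymethoxy)-2,4-bis(3-methylbut-2-en-1-yl)benzene | CC(C)=CCc1c(OCOC)c(CC=C(C)C)c(OCOC)cc1OCOC | intermediate
8 | [2,4,6-tris(methoxymethoxy)-3,5-bis(3-methylbut-2-en-1-yl)phenyl]lithium | CC(C)=CCc1c(OCOC)c(CC=C(C)C)c(OCOC)c([Li])c1OCOC | intermediate (not isolated)
9 | lithium (dimethylamino)[2,4,6-tris(methoxymethoxy)-3,5-bis(3-methylbut-2-en-1-yl)phenyl]methanolate (racemic) | CC(C)=CCc1c(OCOC)c(CC=C(C)C)c(OCOC)c(C(O[Li])N(C)C)c1OCOC | intermediate (not isolated)
10 | 2,4,6-tris(methoxymethoxy)-3,5-bis(3-methylbut-2-en-1-yl)benzaldehyde | CC(C)=CCc1c(OCOC)c(CC=C(C)C)c(OCOC)c(C=O)c1OCOC | intermediate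
11 | (E)-2,4,6-tris(methoxymethoxy)-3,5-bis(3-methylbut-2-en-1-yl)benzaldehyde oxime | CC(C)=CCc1c(OCOC)c(CC=C(C)C)c(OCOC)c(/C=N/O)c1OCOC | intermediate
12 | 2,4,6-tris(methoxymethoxy)-3,5-bis(3-methylbut-2-en-1-yl)benzonitrile oxide | CC(C)=CCc1c(OCOC)c(CC=C(C)C)c(OCOC)c(C#[N+][O-])c1OCOC | intermediate
13 | 4-iodophenol | Oc1ccc(I)cc1 | starting material
14 | 1-iodo-4-(methoxymethoxy)benzene | COCOc1ccc(I)cc1 | intermediate
15 | trimethylsilylacetylene | C#C[Si](C)(C)C | starting material
16 | {[4-(methoxymethoxy)phenyl]ethynyl}trimethylsilane | COCOc1ccc(C#C[Si](C)(C)C)cc1 | intermediate (not isolated)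
17 | 1-ethynyl-4-(methoxymethoxy)benzene | C#Cc1ccc(OCOC)cc1 | intermediate
18 | 3-[2,4,6-tris(methoxymethoxy)-3,5-bis(3-methylbut-2-en-1-yl)phenyl]-5-[4-(methoxymethoxy)phenyl]isoxazole | CC(C)=CCc1c(OCOC)c(CC=C(C)C)c(OCOC)c(-c2cc(-c3ccc(OCOC)cc3)on2)c1OCOC | intermediate
19 | {3-[2,4,6-tris(methoxymethoxy)-3,5-bis(3-methylbut-2-en-1-yl)phenyl]-5-[4-(methoxymethoxy)phenyl]isoxazol-4-yl}lithium | CC(C)=CCc1c(OCOC)c(CC=C(C)C)c(OCOC)c(-c2noc(-c3ccc(OCOC)cc3)c2[Li])c1OCOC | intermediate (not isolated)
20 | 3-[2,4,6-tris(methoxymethoxy)-3,5-bis(3-methylbut-2-en-1-yl)phenyl]-5-[4-(methoxymethoxy)phenyl]-4-(4,4,5,5-tetramethyl-1,3,2-dioxaborolan-2-yl)isoxazole | CC(C)=CCc1c(OCOC)c(CC=C(C)C)c(OCOC)c(-c2noc(-c3ccc(OCOC)cc3)c2B4OC(C)(C)C(C)(C)O4)c1OCOC | intermediate (not isolated)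
21 | 3-[2,4,6-tris(methoxymethoxy)-3,5-bis(3-methylbut-2-en-1-yl)phenyl]-5-[4-(methoxymethoxy)phenyl]isoxazol-4-ol | CC(C)=CCc1c(OCOC)c(CC=C(C)C)c(OCOC)c(-c2noc(-c3ccc(OCOC)cc3)c2O)c1OCOC | intermediate
22 | 4-(methoxymethoxy)-3-[2,4,6-tris(methoxymethoxy)-3,5-bis(3-methylbut-2-en-1-yl)phenyl]-5-[4-(methoxymethoxy)phenyl]isoxazole | CC(C)=CCc1c(OCOC)c(CC=C(C)C)c(OCOC)c(-c2noc(-c3ccc(OCOC)cc3)c2OCOC)c1OCOC | intermediate
23 | (E)-3-amino-2-(methoxymethoxy)-1-[4-(methoxymethoxy)phenyl]-3-[2,4,6-tris(methoxymethoxy)-3,5-bis(3-methylbut-2-en-1-yl)phenyl]prop-2-en-1-one | N/C(=C(/OCOC)C(=O)c1ccc(OCOC)cc1)c1c(OCOC)c(CC=C(C)C)c(OCOC)c(CC=C(C)C)c1OCOC | intermediate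
24 | 6,8-diprenylkaempferol | CC(C)=CCc1c(O)c(CC=C(C)C)c2oc(-c3ccc(O)cc3)c(O)c(=O)c2c1O | target

**Step count and risks**

Total step count: 13. Longest linear sequence: 11 steps (steps 1–6, then 9–13); steps 7–8 form the two-step side branch.

Steps most likely to fail:

1. Step 9. The cycloaddition may be too slow at the dipole carbon, which is flanked by two MOM-oxy groups that are themselves pushed inward by the prenyl groups. Thermal rearrangement of the nitrile oxide to the isocyanate, or slow intermolecular consumption by prenyl alkenes, could then outrun ring formation. The fallback replaces the concerted dipolar addition by a stepwise anionic one and sets out from nitrile oxide 12. Commercial 4-hydroxyacetophenone is protected (MOMCl, iPr2NEt, CH2Cl2) as 1-[4-(methoxymethoxy)phenyl]ethanone F1. LiN(iPr)2 in THF at −78 °C converts it into lithium 1-[4-(methoxymethoxy)phenyl]ethenolate F2. The enolate carbon adds to the nitrile oxide carbon of 12 (−78 → 0 °C) and the oximate oxygen closes onto the ketone, which after aqueous quench should give racemic 3-[2,4,6-tris(methoxymethoxy)-3,5-bis(3-methylbut-2-en-1-yl)phenyl]-5-[4-(methoxymethoxy)phenyl]-4,5-dihydroisoxazol-5-ol F3. Warming F3 with Na2CO3 in aqueous MeOH (base-mediated dehydration and aromatisation, which keeps the acetals) brings the route back to isoxazole 18.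

2. Step 10. Site selectivity of the deprotonation may be lost, through metalation ortho to the ring B acetal, removal of a benzylic-allylic prenyl hydrogen, or butyl addition to the heterocycle. The fallback carries the boron in on the dipolarophile and sets out from alkyne 17 and nitrile oxide 12. n-BuLi (THF, −78 °C) converts 17 into {[4-(methoxymethoxy)phenyl]ethynyl}lithium F4, which is trapped with iPrOBpin and released with anhydrous HCl in Et2O at −78 °C as 2-{[4-(methoxymethoxy)phenyl]ethynyl}-4,4,5,5-tetramethyl-1,3,2-dioxaborolane F5. Thermal cycloaddition of F5 with 12 (DME or toluene, 60–80 °C) should place boron on the isoxazole C4, the regiochemistry known for 2-substituted alkynylboronates with hindered aryl nitrile oxides, and so give boronate 20 as an isolated compound. Oxidation with H2O2 and aq. NaOH then returns to isoxazol-4-ol 21 without any strong base meeting the isoxazole.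

3. Step 13. During the time needed to cleave five acetals, the freed C5 and C7 hydroxyls may add across the neighbouring prenyl double bonds under protic acid (dimethylchroman formation), or the alkenes may be hydrated. The fallback separates deprotection from ring closure and sets out from enaminone 23. ZnBr2 and propane-1-thiol in CH2Cl2 at 0 °C should cleave the acetals within minutes by thiol capture of the oxocarbenium ions, without protic acid, to give (E)-3-amino-2-hydroxy-1-(4-hydroxyphenyl)-3-[2,4,6-trihydroxy-3,5-bis(3-methylbut-2-en-1-yl)phenyl]prop-2-en-1-one F6, handled under argon and not purified. F6 is then closed in aqueous AcOH/THF at 40 °C, where the ortho hydroxyl condenses with the C2 ketone and the C4 iminium is hydrolysed, to reach target 24.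

Further compounds
F1 | step 9 | 1-[4-(methoxymethoxy)phenyl]ethanone | CC(=O)c1ccc(OCOC)cc1
F2 | step 9 | lithium 1-[4-(methoxymethoxy)phenyl]ethenolate | C=C(O[Li])c1ccc(OCOC)cc1
F3 | step 9 | 3-[2,4,6-tris(methoxymethoxy)-3,5-bis(3-methylbut-2-en-1-yl)phenyl]-5-[4-(methoxymethoxy)phenyl]-4,5-dihydroisoxazol-5-ol (racemic) | CC(C)=CCc1c(OCOC)c(CC=C(C)C)c(OCOC)c(C2=NOC(O)(c3ccc(OCOC)cc3)C2)c1OCOC
F4 | step 10 | {[4-(methoxymethoxy)phenyl]ethynyl}lithium | [Li]C#Cc1ccc(OCOC)cc1
F5 | step 10 | 2-{[4-(methoxymethoxy)phenyl]ethynyl}-4,4,5,5-tetramethyl-1,3,2-dioxaborolane | COCOc1ccc(C#CB2OC(C)(C)C(C)(C)O2)cc1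
F6 | step 13 | (E)-3-amino-2-hydroxy-1-(4-hydroxyphenyl)-3-[2,4,6-trihydroxy-3,5-bis(3-methylbut-2-en-1-yl)phenyl]prop-2-en-1-one | N/C(=C(/O)C(=O)c1ccc(O)cc1)c1c(O)c(CC=C(C)C)c(O)c(CC=C(C)C)c1O
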